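**Retrosynthetic overview**
- The target comes from hydrogenolysis of its 5,7-dibenzyl ether, which comes from 3-O-methylation of the flavonol. The flavonol comes from C3 hydroxylation (epoxidation of C2=C3) of 5,7-bis(benzyloxy)-6,8,4'-trimethoxyflavone.
- Ring C is the only ring that has to be made. It closes at O1–C2 by oxidative cyclisation of a 2'-hydroxychalcone.
- The key C–C bond is C2–C3 of the flavone. It is formed by an intermolecular Claisen–Schmidt aldol condensation of a fully substituted ring-A acetophenone with p-anisaldehyde (ring B).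
- The ring-A ketone comes from phloroacetophenone by 4,6-di-O-benzylation, 3,5-dibromination and a double copper-catalysed methoxylation.
- Order: rings A and B are bought as arenes, ring A is fully decorated first, the fragments are joined, and then ring C is closed and oxygenated.

Assumption: the target has no stereocentre or stereogenic axis, so there is no enantiomer to select. The transient stereo-elements of the route (chalcone E-alkene; racemic aldol, flavanone and epoxide centres) are all erased before the target.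

**Step 1**
Reactants: 1 phloroacetophenone (2',4',6'-trihydroxyacetophenone, dried from its monohydrate)
Product: 2 dibenzyl ether 1-[4,6-bis(benzyloxy)-2-hydroxyphenyl]ethanone
Conditions: BnBr (2.1 equiv), K2CO3 (2.2 equiv), DMF, rt to 60 °C, 6 h
Reagents that add atoms: benzyl bromide, BrCc1ccccc1
Why: Williamson ether synthesis in which the 4-OH and one of the two equivalent ortho-OH groups are alkylated, while the last OH stays free because its strong hydrogen bond to the acetyl C=O makes it much less nucleophilic, so two equivalents of BnBr give a single dibenzyl ether.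

**Step 2**
Reactants: 2 dibenzyl ether 1-[4,6-bis(benzyloxy)-2-hydroxyphenyl]ethanone
Product: 3 dibromide 1-[4,6-bis(benzyloxy)-3,5-dibromo-2-hydroxyphenyl]ethanone
Conditions: NBS (2.1 equiv), CH2Cl2/MeCN, 0 °C to rt, dark
Reagents that add atoms: N-bromosuccinimide, O=C1CCC(=O)N1Br
Why: Electrophilic aromatic bromination, in which C3 and C5 are the only free ring positions and each is ortho/para to three oxygen donors, so they react far faster than the benzyl rings, the benzylic CH2 groups (no radical initiation in the dark) or the methyl ketone.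

**Step 3**
Reactants: 3 dibromide 1-[4,6-bis(benzyloxy)-3,5-dibromo-2-hydroxyphenyl]ethanone
Product: 4 ring-A ketone 1-[4,6-bis(benzyloxy)-2-hydroxy-3,5-dimethoxyphenyl]ethanone
Conditions: NaOMe (8 equiv, 5.4 M in MeOH), CuBr (0.3 equiv), DMF, 110 °C, N2, 8 h; then 1 M HCl
Reagents that add atoms: sodium methoxide, [Na+].[O-]C
Why: Ullmann-type C–O coupling catalysed by monovalent copper, the same double methanolysis that converts 3,5-dibromo-4-hydroxybenzaldehyde into syringaldehyde, and both the benzyl ethers and the phenoxide-deactivated ketone tolerate NaOMe (no ester co-catalyst is added, so the acetyl group cannot undergo a Claisen reaction).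

**Step 4 (key step)**
Reactants: 4 ring-A ketone 1-[4,6-bis(benzyloxy)-2-hydroxy-3,5-dimethoxyphenyl]ethanone; 5 p-anisaldehyde (4-methoxybenzaldehyde, 1.3 equiv)
Product: 7 chalcone (E)-1-[4,6-bis(benzyloxy)-2-hydroxy-3,5-dimethoxyphenyl]-3-(4-methoxyphenyl)prop-2-en-1-one, via racemic aldol adduct 6 (not isolated)
Conditions: KOH (50% aq, 10 equiv), EtOH, rt, 24–48 h; then cold 1 M HCl
Reagents that add atoms: none
Why: Claisen–Schmidt crossed aldol condensation, in which only 4 can form an enolate and 5 is a non-enolisable aldehyde, the racemic carbinol centre of 6 is erased by E1cB dehydration, and conjugation gives only the (E)-enone, as is well known for 2-hydroxy-3,4,5,6-tetraalkoxyacetophenones.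

**Step 5**
Reactants: 7 chalcone (E)-1-[4,6-bis(benzyloxy)-2-hydroxy-3,5-dimethoxyphenyl]-3-(4-methoxyphenyl)prop-2-en-1-one
Product: 9 flavone 5,7-bis(benzyloxy)-6,8-dimethoxy-2-(4-methoxyphenyl)-4H-chromen-4-one, via racemic flavanone 8 (not isolated)
Conditions: I2 (0.1 equiv), DMSO, 130 °C, 2 h; aq Na2S2O3 work-up
Reagents that add atoms: none
Why: Iodine–DMSO oxidative cyclisation, in which intramolecular oxa-Michael addition of the 2'-OH closes ring C to 8, α-iodination and loss of HI give the pyranone while DMSO reoxidises HI to I2, and the racemic C2 centre of 8 disappears.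

**Step 6**
Reactants: 9 flavone 5,7-bis(benzyloxy)-6,8-dimethoxy-2-(4-methoxyphenyl)-4H-chromen-4-one
Product: 11 flavonol 5,7-bis(benzyloxy)-3-hydroxy-6,8-dimethoxy-2-(4-methoxyphenyl)-4H-chromen-4-one, via racemic 2,3-epoxide 10 (not isolated)
Conditions: DMDO (0.08 M in acetone, freshly distilled, 2–3 equiv), CH2Cl2, 0 °C, 12 h; evaporate; p-TsOH·H2O (0.1 equiv), CH2Cl2, rt
Reagents that add atoms: dimethyldioxirane, CC1(C)OO1
Why: Epoxidation of the enol-ether C2=C3 bond with neutral DMDO followed by acid-catalysed epoxide opening through the C2 oxocarbenium ion and loss of H-3, a net C3 hydroxylation established for fully O-alkylated polyalkoxyflavones that erases both racemic epoxide centres.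

**Step 7**
Reactants: 11 flavonol 5,7-bis(benzyloxy)-3-hydroxy-6,8-dimethoxy-2-(4-methoxyphenyl)-4H-chromen-4-one
Product: 12 methyl ether 5,7-bis(benzyloxy)-3,6,8-trimethoxy-2-(4-methoxyphenyl)-4H-chromen-4-one
Conditions: MeI (2 equiv), K2CO3 (2 equiv), acetone, reflux, 6 h
Reagents that add atoms: iodomethane, CI
Why: Williamson O-methylation of the only free, acidic enolic OH, so no selectivity question arises.

**Step 8**
Reactants: 12 methyl ether 5,7-bis(benzyloxy)-3,6,8-trimethoxy-2-(4-methoxyphenyl)-4H-chromen-4-one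
Product: 13 5,7-dihydroxy-3,6,8-trimethoxy-2-(4-methoxyphenyl)-4H-chromen-4-one
Conditions: H2 (1 atm), 10% Pd/C, EtOAc/MeOH 1:1, rt, 4 h
Reagents that add atoms: none
Why: Catalytic hydrogenolysis cleaves only the two benzyl aryl ethers, since the methyl ethers are inert and the tetrasubstituted vinylogous-ester C2=C3 bond of the chromone is not reduced at 1 atm, and the product has no stereocentre.

**Compound list**
1 | phloroacetophenone (2',4',6'-trihydroxyacetophenone) | CC(=O)c1c(O)cc(O)cc1O | starting material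
2 | 1-[4,6-bis(benzyloxy)-2-hydroxyphenyl]ethanone | CC(=O)c1c(O)cc(OCc2ccccc2)cc1OCc1ccccc1 | intermediate
3 | 1-[4,6-bis(benzyloxy)-3,5-dibromo-2-hydroxyphenyl]ethanone | CC(=O)c1c(O)c(Br)c(OCc2ccccc2)c(Br)c1OCc1ccccc1 | intermediate
4 | 1-[4,6-bis(benzyloxy)-2-hydroxy-3,5-dimethoxyphenyl]ethanone | CC(=O)c1c(O)c(OC)c(OCc2ccccc2)c(OC)c1OCc1ccccc1 | intermediate
5 | p-anisaldehyde (4-methoxybenzaldehyde) | COc1ccc(C=O)cc1 | starting material
6 | racemic aldol adduct 1-[4,6-bis(benzyloxy)-2-hydroxy-3,5-dimethoxyphenyl]-3-hydroxy-3-(4-methoxyphenyl)propan-1-one (not isolated) | COc1ccc(C(O)CC(=O)c2c(O)c(OC)c(OCc3ccccc3)c(OC)c2OCc2ccccc2)cc1 | intermediate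
7 | (E)-1-[4,6-bis(benzyloxy)-2-hydroxy-3,5-dimethoxyphenyl]-3-(4-methoxyphenyl)prop-2-en-1-one | COc1ccc(/C=C/C(=O)c2c(O)c(OC)c(OCc3ccccc3)c(OC)c2OCc2ccccc2)cc1 | intermediate
8 | racemic flavanone 5,7-bis(benzyloxy)-6,8-dimethoxy-2-(4-methoxyphenyl)chroman-4-one (not isolated) | COc1ccc(C2CC(=O)c3c(OCc4ccccc4)c(OC)c(OCc4ccccc4)c(OC)c3O2)cc1 | intermediate
9 | 5,7-bis(benzyloxy)-6,8-dimethoxy-2-(4-methoxyphenyl)-4H-chromen-4-one | COc1ccc(-c2oc3c(OC)c(OCc4ccccc4)c(OC)c(OCc4ccccc4)c3c(=O)c2)cc1 | intermediate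
10 | racemic cis-fused 2,3-epoxide of 9, 2,3-epoxy-5,7-bis(benzyloxy)-6,8-dimethoxy-2-(4-methoxyphenyl)chroman-4-one (not isolated) | COc1ccc(C23OC2C(=O)c2c(OCc4ccccc4)c(OC)c(OCc4ccccc4)c(OC)c2O3)cc1 | intermediate
11 | 5,7-bis(benzyloxy)-3-hydroxy-6,8-dimethoxy-2-(4-methoxyphenyl)-4H-chromen-4-one | COc1ccc(-c2oc3c(OC)c(OCc4ccccc4)c(OC)c(OCc4ccccc4)c3c(=O)c2O)cc1 | intermediate
12 | 5,7-bis(benzyloxy)-3,6,8-trimethoxy-2-(4-methoxyphenyl)-4H-chromen-4-one | COc1ccc(-c2oc3c(OC)c(OCc4ccccc4)c(OC)c(OCc4ccccc4)c3c(=O)c2OC)cc1 | intermediate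
13 | 5,7-dihydroxy-3,6,8-trimethoxy-2-(4-methoxyphenyl)-4H-chromen-4-one (achiral) | COc1ccc(-c2oc3c(OC)c(O)c(OC)c(O)c3c(=O)c2OC)cc1 | target

**Totals**
Total step count: 8. Longest linear sequence: 8 steps (1 to 13); 5 enters at step 4.

**Three steps most likely to fail**

Step 3 (double methoxylation). The dangers are hydrodebromination, slow coupling at the C5–Br bond that is flanked by two benzyloxy groups, and attack of methoxide on the benzyl ethers.
The fallback postpones the oxygenation of ring A to the very end. There both C–Br bonds sit next to free phenoxides, the situation in which 6,8-dibromo-5,7-dihydroxyflavones are known to undergo clean double methanolysis. It sets out from 2 and comes back to the route at 13.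
Compounds 2 and 5 are condensed (KOH, EtOH, rt) to (E)-4',6'-bis(benzyloxy)-2'-hydroxy-4-methoxychalcone F1. This is cyclised (I2 cat., DMSO, 130 °C) to 5,7-bis(benzyloxy)-4'-methoxyflavone F2, oxidised (DMDO, then p-TsOH) to 5,7-bis(benzyloxy)-3-hydroxy-4'-methoxyflavone F3, and methylated (MeI, K2CO3) to 5,7-bis(benzyloxy)-3,4'-dimethoxyflavone F4. Hydrogenolysis (H2, Pd/C) gives ermanin F5 (5,7-dihydroxy-3,4'-dimethoxyflavone).
NBS (2.05 equiv, DMF, 0 °C) then brominates only the strongly activated ring A to give 6,8-dibromoermanin F6. NaOMe/CuBr in DMF–MeOH at 110 °C replaces both bromines to give 13. A ring opening and reclosure of the pyranone under base is harmless, because ring A is symmetric.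

Step 6 (C3 hydroxylation with DMDO). The dangers are incomplete conversion of the 5-alkoxyflavone, over-oxidation of the flavonol once it has formed, and slow oxidation of the benzylic CH2 groups.
The fallback replaces electrophilic oxygen transfer by deprotonation, borylation and oxidation. It sets out from 9 and comes back at 11.
Compound 9 is lithiated at C3 with LiN(i-Pr)2 (1.3 equiv, THF, −78 °C) and trapped with B(OMe)3 to give dimethyl [5,7-bis(benzyloxy)-6,8-dimethoxy-2-(4-methoxyphenyl)-4-oxo-4H-chromen-3-yl]boronate F7. This is oxidised in the same flask with H2O2/AcOH (0 °C to rt) to 11.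

Step 5 (I2/DMSO oxidative cyclisation). The dangers are partial loss of the peri 5-O-benzyl group through HI at 130 °C and stalling at flavanone 8.
The fallback avoids any oxidation by joining the fragments at the flavone oxidation level. It sets out from 4 and comes back at 9.
Compound 4 is converted with LiN(SiMe3)2 (3.2 equiv, THF, −78 °C) into its phenoxide–enolate dianion. The dianion is C-acylated with 4-methoxybenzoyl chloride (1.0 equiv, −78 °C to rt) in an intermolecular Claisen-type condensation. This gives the β-diketone 1-[4,6-bis(benzyloxy)-2-hydroxy-3,5-dimethoxyphenyl]-3-(4-methoxyphenyl)propane-1,3-dione F8, which is cyclodehydrated (p-TsOH·H2O, toluene, 90 °C) to 9.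

**Further compounds**
F1 | step 3 | (E)-1-[4,6-bis(benzyloxy)-2-hydroxyphenyl]-3-(4-methoxyphenyl)prop-2-en-1-one | COc1ccc(/C=C/C(=O)c2c(O)cc(OCc3ccccc3)cc2OCc2ccccc2)cc1
F2 | step 3 | 5,7-bis(benzyloxy)-2-(4-methoxyphenyl)-4H-chromen-4-one | COc1ccc(-c2cc(=O)c3c(OCc4ccccc4)cc(OCc4ccccc4)cc3o2)cc1
F3 | step 3 | 5,7-bis(benzyloxy)-3-hydroxy-2-(4-methoxyphenyl)-4H-chromen-4-one | COc1ccc(-c2oc3cc(OCc4ccccc4)cc(OCc4ccccc4)c3c(=O)c2O)cc1
F4 | step 3 | 5,7-bis(benzyloxy)-3-methoxy-2-(4-methoxyphenyl)-4H-chromen-4-one | COc1ccc(-c2oc3cc(OCc4ccccc4)cc(OCc4ccccc4)c3c(=O)c2OC)cc1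
F5 | step 3 | ermanin, 5,7-dihydroxy-3-methoxy-2-(4-methoxyphenyl)-4H-chromen-4-one | COc1ccc(-c2oc3cc(O)cc(O)c3c(=O)c2OC)cc1
F6 | step 3 | 6,8-dibromo-5,7-dihydroxy-3-methoxy-2-(4-methoxyphenyl)-4H-chromen-4-one | COc1ccc(-c2oc3c(Br)c(O)c(Br)c(O)c3c(=O)c2OC)cc1
F7 | step 6 | dimethyl [5,7-bis(benzyloxy)-6,8-dimethoxy-2-(4-methoxyphenyl)-4-oxo-4H-chromen-3-yl]boronate | COc1ccc(-c2oc3c(OC)c(OCc4ccccc4)c(OC)c(OCc4ccccc4)c3c(=O)c2B(OC)OC)cc1
F8 | step 5 | 1-[4,6-bis(benzyloxy)-2-hydroxy-3,5-dimethoxyphenyl]-3-(4-methoxyphenyl)propane-1,3-dione | COc1ccc(C(=O)CC(=O)c2c(O)c(OC)c(OCc3ccccc3)c(OC)c2OCc2ccccc2)cc1
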